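**Retrosynthetic overview**
1. Target 36 ⇐ tenfold O-demethylation of 35 ⇐ Horner–Wadsworth–Emmons union of the western benzofuranylmethyl phosphonate 34 (aryloxy ketone cyclodehydration, then C2–H arylation) with the eastern aldehyde 25.
2. 25 ⇐ nickel-catalysed arylation at Cα of seven-ring alcohol 19 (ring C enters trans to the Cβ aryl) ⇐ Friedel–Crafts opening of the stilbene oxide of 17 by ring B (seven-membered ring = C3, C3a, C4, Cα, Cβ and two ring B carbons).
3. 17 ⇐ dihydrobenzofuran 13 ⇐ triaryl oxirane 9 by the key step, which forms the aryl ether bond O1–C7a and closes the furan ring in a fluoride-triggered relay: epoxide → para-quinone methide → oxa-Michael addition → rearomatisation.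
4. Enabling feature: in ring A (C3a, C4, C5, C6, C7, C7a of the eastern dihydrobenzofuran) the C6 oxygen is para to C3a, the carbon that carries C3; the quinone methide C6=O/C3a=C3 therefore has its enone β-carbon C7a five atoms from the oxygen on C2, while the other β-carbon C4 is blocked by a carbon substituent.
5. Ring order: west, furan ring then 2-aryl group; east, oxirane → dihydrofuran ring (key) → seven-membered carbocycle; stereo relay C2 (epoxidation) → C3 (key step) → Cβ → Cα, with C2 finally equilibrated to trans.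

Key step: step 5

Remark: the protonation that ends step 5 is assumed to be kinetic and anti to the C2 aryl group (2,3-cis product); this fixes the enantiomer of the epoxidation ketone in step 4 (taken as purchasable, like Weinreb amide 3), and the cis relationship is corrected to trans in step 12.

**Step 1**
Reactants: 1 4-bromo-3-(hydroxymethyl)phenol
Product: 2 4-bromo-3-(triisopropylsilyloxymethyl)phenyl triisopropylsilyl ether
Conditions: TIPSCl (2.4 equiv), imidazole, DMF, 23 °C
Reagents that add atoms: chlorotriisopropylsilane CC(C)[Si](Cl)(C(C)C)C(C)C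
Why: Standard silylation of a phenol and a primary alcohol with a silyl chloride and imidazole; no stereocentre is involved.

**Step 2**
Reactants: 2 bis-silyl ether; 3 N-methoxy-N-methyl-3,5-dimethoxybenzamide
Product: 5 (3,5-dimethoxyphenyl)[2-(triisopropylsilyloxymethyl)-4-(triisopropylsilyloxy)phenyl]methanone, via aryllithium 4 (not isolated)
Conditions: n-BuLi, THF, −78 °C; then 3, −78 → 0 °C; aq. NH4Cl
Reagents that add atoms: none
Why: Bromine–lithium exchange gives aryllithium 4, held at −78 °C so that the ortho silyl group does not migrate (retro-Brook), and acylation stops at the ketone through the chelated tetrahedral intermediate (Weinreb ketone synthesis).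

**Step 3**
Reactants: 5 diaryl ketone; 6 (4-methoxybenzyl)magnesium chloride
Product: 8 1-(3,5-dimethoxyphenyl)-2-(4-methoxyphenyl)-1-[2-(triisopropylsilyloxymethyl)-4-(triisopropylsilyloxy)phenyl]ethene (E/Z mixture), via tertiary carbinol 7 (not isolated)
Conditions: 6, THF, 0 °C; aq. NH4Cl; crude 7: MsCl, Et3N, CH2Cl2, 0 → 23 °C
Reagents that add atoms: none
Why: Grignard addition to the diaryl ketone and E1-type dehydration of the tertiary dibenzylic carbinol through its mesylate should give the triarylethylene as an E/Z mixture, which is acceptable because both isomers converge in steps 4 and 5.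

**Step 4**
Reactants: 8 triarylethylene
Product: 9 (3S)-2-(3,5-dimethoxyphenyl)-3-(4-methoxyphenyl)-2-[2-(triisopropylsilyloxymethyl)-4-(triisopropylsilyloxy)phenyl]oxirane (mixture of C2 epimers)
Conditions: L-fructose-derived Shi ketone (30 mol%), Oxone (2KHSO5·KHSO4·K2SO4), K2CO3, Na2B4O7 buffer (pH 10.5), n-Bu4NHSO4, MeCN/dimethoxymethane/H2O, 0 °C; purification on Et3N-deactivated silica
Reagents that add atoms: potassium peroxymonosulfate (active component of Oxone) [K+].[O-]S(=O)(=O)OO
Why: Shi asymmetric epoxidation (chiral dioxirane, spiro transition state) of a trisubstituted aryl olefin; the catalyst distinguishes H from aryl at the CH carbon and treats the two aryl groups on the other carbon alike, so both olefin isomers are expected to give the (3S) oxirane carbon (the later C2), while the quaternary carbon stays an epimer mixture that is erased in step 5.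

**Step 5**
Reactants: 9 triaryl oxirane
Product: 13 (2R,3S)-3-(3,5-dimethoxyphenyl)-4-(hydroxymethyl)-2-(4-methoxyphenyl)-2,3-dihydro-1-benzofuran-6-ol (2,3-cis), via phenoxide epoxide 10 (not isolated), via quinone methide alkoxide 11 (not isolated), via isoaromatic enolate 12 (not isolated)
Conditions: n-Bu4NF (1.1 equiv), t-BuOH (5 equiv), THF, −20 → 0 °C; then n-Bu4NF (1.5 equiv), 23 °C; AcOH quench; chromatography (removes any 2,3-trans isomer)
Reagents that add atoms: none
Why: Proposed new method: fluoride frees the C6 phenoxide 10, which opens the para-placed oxirane at its benzylic carbon to the para-quinone methide 11 carrying a secondary alkoxide; this alkoxide adds to the enone β-carbon C7a and the isoaromatic enolate 12 rearomatises by a tert-butanol-mediated 1,3-proton shift from C7a to C3, so that the epoxide is isomerised to the dihydrobenzofuran in a formal C–H etherification without external oxidant (the second portion of fluoride then removes the primary silyl ether). The closest known reactions are the phenoxide-triggered opening of 4-hydroxyphenyl epoxides to quinone methides, the oxa-Michael closure of hydroxyethyl cyclohexadienones to hexahydrobenzofuranones, and the base-mediated isotoluene-to-arene tautomerisation. The furan ring closes in a 5-exo-trig mode on the C7=C7a enone bond, and the driving force is the recovery of aromaticity in the last proton shift. The C2 stereocentre comes unchanged from the oxirane because its C–O bond is never broken, and the new C3 stereocentre is set by kinetic protonation of the planar benzylic anion on the face anti to the C2 aryl group, which should give the 2,3-cis isomer. The step needs attack at C7a instead of C4 or the methide carbon: C4 carries the CH2OSi group, so addition there gives a quaternary adduct that cannot aromatise and reverts, closure at the methide carbon only returns the strained epoxide, and the two quinone methide geometries interconvert through that epoxide, so all material funnels through the C7a adduct. The competing 1,2-hydride shift of alkoxide 11 to a ketone is kept slow by the low temperature and the fast intramolecular oxygen attack.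

**Step 6**
Reactants: 13 dihydrobenzofuranol
Product: 14 [(2R,3S)-3-(3,5-dimethoxyphenyl)-6-methoxy-2-(4-methoxyphenyl)-2,3-dihydro-1-benzofuran-4-yl]methanol
Conditions: MeI, K2CO3, acetone, 23 °C
Reagents that add atoms: iodomethane CI
Why: Williamson O-methylation of the phenol with K2CO3, which leaves the primary benzylic alcohol and both stereocentres untouched.

**Step 7**
Reactants: 14 benzylic alcohol
Product: 15 (2R,3S)-3-(3,5-dimethoxyphenyl)-6-methoxy-2-(4-methoxyphenyl)-2,3-dihydro-1-benzofuran-4-carbaldehyde
Conditions: MnO2, CH2Cl2, 23 °C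
Reagents that add atoms: none
Why: MnO2 oxidation of a benzylic alcohol to the aldehyde under neutral conditions, chosen because acid could trigger a Bradsher-type Friedel–Crafts attack of ring B on the aldehyde.

**Step 8**
Reactants: 15 aldehyde; 16 diethyl (4-methoxybenzyl)phosphonate
Product: 17 (2R,3S)-3-(3,5-dimethoxyphenyl)-6-methoxy-2-(4-methoxyphenyl)-4-[(E)-2-(4-methoxyphenyl)ethenyl]-2,3-dihydro-1-benzofuran (2,3-cis epimer of ε-viniferin pentamethyl ether)
Conditions: 16, t-BuOK, THF, 0 °C; then 15, 0 → 23 °C
Reagents that add atoms: none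
Why: Horner–Wadsworth–Emmons olefination of a benzylic phosphonate with an aryl aldehyde should give the E-stilbene, and the weakly basic phosphonate anion does not deprotonate C3–H.

**Step 9**
Reactants: 17 stilbene
Product: 19 tetracyclic alcohol: 17 in which Cβ (bearing the 4-methoxyphenyl group) is bonded to the ortho carbon of ring B and Cα (on C4) carries OH; Cβ S, C3 S, C2 R, Cα epimer mixture, via stilbene oxide 18 (not isolated)
Conditions: dimethyldioxirane, acetone, 0 °C; evaporate; BF3·OEt2 (20 mol%), CH2Cl2, −78 °C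
Reagents that add atoms: dimethyldioxirane CC1(C)OO1
Why: Dioxirane epoxidation of the electron-rich stilbene is followed by Lewis-acid opening at the 4-methoxybenzylic carbon Cβ and intramolecular Friedel–Crafts attack by the ortho position of ring B (seven-membered ring, the ampelopsin A-type cyclisation); because Cβ reacts as an open benzylic cation both epoxide diastereomers converge, and the C3 stereocentre holds ring B over one face of ring A so that the Cβ aryl group should take the outward position on the convex face with Cβ–H pointing over ring A, while Cα–OH forms as an epimer mixture that is erased in step 11.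

**Step 10**
Reactants: 20 3-iodo-4-methoxybenzaldehyde
Product: 21 2-(3-iodo-4-methoxyphenyl)-1,3-dioxolane
Conditions: HOCH2CH2OH, p-TsOH (cat.), toluene, reflux (Dean–Stark)
Reagents that add atoms: ethylene glycol OCCO
Why: Acid-catalysed acetalisation with azeotropic removal of water protects the aldehyde for the organozinc chemistry.

**Step 11**
Reactants: 19 tetracyclic alcohol; 21 aryl iodide
Product: 24 tetracyclic acetal: 19 with Cα–OH replaced by 5-(1,3-dioxolan-2-yl)-2-methoxyphenyl (ring C); Cα R, Cβ S, C3 S, C2 R, via mesylate 22 (not isolated), via arylzinc iodide 23 (not isolated)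
Conditions: 21, Zn dust, LiCl, THF, 50 °C (gives 23); 19, MsCl, Et3N, THF, −20 °C (gives 22); then NiBr2·diglyme (10 mol%), 4,4′-di-tert-butyl-2,2′-bipyridine (12 mol%), 23, THF/DMA, −20 → 0 °C
Reagents that add atoms: none
Why: Nickel-catalysed Negishi arylation of a secondary benzylic mesylate with an arylzinc iodide proceeds through a benzylic radical and is stereoconvergent; the planar Cα radical should be captured on the open outward face anti to the neighbouring Cβ aryl group, which sets the Cα/Cβ trans relationship from either carbinol epimer.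

**Step 12**
Reactants: 24 tetracyclic acetal
Product: 25 tetracyclic aldehyde: ring C = 5-formyl-2-methoxyphenyl; Cα R, Cβ S, C3 S, C2 S (2,3-trans)
Conditions: CF3CO2H/CH2Cl2 (1:4), H2O (5 equiv), 0 → 23 °C, short reaction time
Reagents that add atoms: water O
Why: Aqueous trifluoroacetic acid hydrolyses the dioxolane and reversibly ionises the C2–O bond to the 4-methoxybenzylic cation, whose reclosure by the C7a phenol equilibrates C2 to the thermodynamically favoured 2,3-trans dihydrobenzofuran (the known acid-mediated cis-to-trans epimerisation of 2-aryl-2,3-dihydrobenzofurans); no hydroxyl group is present that could trap the cation elsewhere.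

**Step 13**
Reactants: 26 methyl 3-hydroxy-5-methoxybenzoate; 27 2-bromo-1-(3,5-dimethoxyphenyl)ethan-1-one
Product: 28 methyl 3-[2-(3,5-dimethoxyphenyl)-2-oxoethoxy]-5-methoxybenzoate
Conditions: K2CO3, acetone, reflux
Reagents that add atoms: none
Why: Williamson O-alkylation of the phenol with an α-bromo ketone (SN2).

**Step 14**
Reactants: 28 aryloxy ketone
Product: 29 methyl 3-(3,5-dimethoxyphenyl)-6-methoxy-1-benzofuran-4-carboxylate
Conditions: Bi(OTf)3 (10 mol%), ClCH2CH2Cl, 80 °C
Reagents that add atoms: none
Why: Lewis-acid-catalysed cyclodehydration of the α-aryloxy ketone (intramolecular Friedel–Crafts hydroxyalkylation, then dehydration) gives the 3-arylbenzofuran; closure is expected at the ring carbon para to the methoxy group, which places the ester at C4.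

**Step 15**
Reactants: 29 3-arylbenzofuran; 30 4-bromoanisole
Product: 31 methyl 3-(3,5-dimethoxyphenyl)-6-methoxy-2-(4-methoxyphenyl)-1-benzofuran-4-carboxylate
Conditions: Pd(OAc)2 (5 mol%), PCy3·HBF4 (10 mol%), t-BuCO2H (30 mol%), K2CO3, DMA, 100 °C
Reagents that add atoms: none
Why: Palladium-catalysed direct C2–H arylation of the benzofuran (concerted metalation–deprotonation with pivalate) at its only free furan position.

**Step 16**
Reactants: 31 benzofuran ester
Product: 32 [3-(3,5-dimethoxyphenyl)-6-methoxy-2-(4-methoxyphenyl)-1-benzofuran-4-yl]methanol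
Conditions: LiAlH4, THF, 0 °C
Reagents that add atoms: none
Why: LiAlH4 reduction of the methyl ester to the primary benzylic alcohol.

**Step 17**
Reactants: 32 benzofuranylmethanol
Product: 34 diethyl {[3-(3,5-dimethoxyphenyl)-6-methoxy-2-(4-methoxyphenyl)-1-benzofuran-4-yl]methyl}phosphonate, via benzylic bromide 33 (not isolated)
Conditions: PBr3, CH2Cl2, 0 °C; then P(OEt)3, 130 °C
Reagents that add atoms: triethyl phosphite CCOP(OCC)OCC
Why: Bromination of the benzylic alcohol with PBr3 and Michaelis–Arbuzov reaction of the crude bromide with triethyl phosphite give the benzylic phosphonate.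

**Step 18**
Reactants: 25 tetracyclic aldehyde; 34 phosphonate
Product: 35 decamethyl ether of the target (E-stilbene; Cα R, Cβ S, C3 S, C2 S)
Conditions: 34, t-BuOK, THF, 0 °C; then 25, 0 → 23 °C
Reagents that add atoms: none
Why: Horner–Wadsworth–Emmons olefination joins the two halves as the E-stilbene, and no stereocentre is touched under these basic conditions.

**Step 19**
Reactants: 35 decamethyl ether
Product: 36 target CNP0339094.1
Conditions: BCl3, n-Bu4NI, CH2Cl2, −78 → 23 °C; then H2O
Reagents that add atoms: none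
Why: Tenfold cleavage of aryl methyl ethers by BCl3 with iodide as the nucleophile, a milder pairing than BBr3 that should spare the stilbene; the 2,3-trans dihydrobenzofuran is the thermodynamic isomer, so reversible ionisation at C2 cannot change it.

**Compound list**
1 | 4-bromo-3-(hydroxymethyl)phenol | OCc1cc(O)ccc1Br | starting material
2 | 4-bromo-3-(triisopropylsilyloxymethyl)phenyl triisopropylsilyl ether | CC(C)[Si](OCc1cc(O[Si](C(C)C)(C(C)C)C(C)C)ccc1Br)(C(C)C)C(C)C | intermediate
3 | N-methoxy-N-methyl-3,5-dimethoxybenzamide | CON(C)C(=O)c1cc(OC)cc(OC)c1 | starting material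
4 | 2-(triisopropylsilyloxymethyl)-4-(triisopropylsilyloxy)phenyllithium | CC(C)[Si](OCc1cc(O[Si](C(C)C)(C(C)C)C(C)C)ccc1[Li])(C(C)C)C(C)C | intermediate (not isolated)
5 | (3,5-dimethoxyphenyl)[2-(triisopropylsilyloxymethyl)-4-(triisopropylsilyloxy)phenyl]methanone | CC(C)[Si](OCc1cc(O[Si](C(C)C)(C(C)C)C(C)C)ccc1C(=O)c1cc(OC)cc(OC)c1)(C(C)C)C(C)C | intermediate
6 | (4-methoxybenzyl)magnesium chloride | COc1ccc(C[Mg]Cl)cc1 | starting material
7 | 1-(3,5-dimethoxyphenyl)-2-(4-methoxyphenyl)-1-[2-(triisopropylsilyloxymethyl)-4-(triisopropylsilyloxy)phenyl]ethanol (racemic) | CC(C)[Si](OCc1cc(O[Si](C(C)C)(C(C)C)C(C)C)ccc1C(O)(Cc1ccc(OC)cc1)c1cc(OC)cc(OC)c1)(C(C)C)C(C)C | intermediate (not isolated)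
8 | 1-(3,5-dimethoxyphenyl)-2-(4-methoxyphenyl)-1-[2-(triisopropylsilyloxymethyl)-4-(triisopropylsilyloxy)phenyl]ethene (E/Z mixture) | CC(C)[Si](OCc1cc(O[Si](C(C)C)(C(C)C)C(C)C)ccc1C(=Cc1ccc(OC)cc1)c1cc(OC)cc(OC)c1)(C(C)C)C(C)C | intermediate
9 | (3S)-2-(3,5-dimethoxyphenyl)-3-(4-methoxyphenyl)-2-[2-(triisopropylsilyloxymethyl)-4-(triisopropylsilyloxy)phenyl]oxirane (C2 epimers) | CC(C)[Si](OCc1cc(O[Si](C(C)C)(C(C)C)C(C)C)ccc1C1(c2cc(OC)cc(OC)c2)O[C@H]1c1ccc(OC)cc1)(C(C)C)C(C)C | intermediate
10 | phenoxide of 9 after loss of the aryl silyl group (tetrabutylammonium salt) | [O-]c1ccc(C2(c3cc(OC)cc(OC)c3)O[C@H]2c2ccc(OC)cc2)c(CO[Si](C(C)C)(C(C)C)C(C)C)c1 | intermediate (not isolated)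
11 | para-quinone methide with the secondary alkoxide on the former oxirane CH carbon | O=C1C=CC(=C(c2cc(OC)cc(OC)c2)[C@@H]([O-])c2ccc(OC)cc2)C(CO[Si](C(C)C)(C(C)C)C(C)C)=C1 | intermediate (not isolated)
12 | isoaromatic 2,7a-dihydrobenzofuran-6-olate (oxa-Michael adduct, C7a sp3) | [O-]C1=CC2O[C@@H](c3ccc(OC)cc3)C(c3cc(OC)cc(OC)c3)=C2C(CO[Si](C(C)C)(C(C)C)C(C)C)=C1 | intermediate (not isolated)
13 | (2R,3S)-3-(3,5-dimethoxyphenyl)-4-(hydroxymethyl)-2-(4-methoxyphenyl)-2,3-dihydro-1-benzofuran-6-ol | OCc1cc(O)cc2c1[C@H](c1cc(OC)cc(OC)c1)[C@H](c1ccc(OC)cc1)O2 | intermediate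
14 | [(2R,3S)-3-(3,5-dimethoxyphenyl)-6-methoxy-2-(4-methoxyphenyl)-2,3-dihydro-1-benzofuran-4-yl]methanol | OCc1cc(OC)cc2c1[C@H](c1cc(OC)cc(OC)c1)[C@H](c1ccc(OC)cc1)O2 | intermediate
15 | (2R,3S)-3-(3,5-dimethoxyphenyl)-6-methoxy-2-(4-methoxyphenyl)-2,3-dihydro-1-benzofuran-4-carbaldehyde | O=Cc1cc(OC)cc2c1[C@H](c1cc(OC)cc(OC)c1)[C@H](c1ccc(OC)cc1)O2 | intermediate
16 | diethyl (4-methoxybenzyl)phosphonate | CCOP(=O)(Cc1ccc(OC)cc1)OCC | starting material
17 | (2R,3S)-3-(3,5-dimethoxyphenyl)-6-methoxy-2-(4-methoxyphenyl)-4-[(E)-2-(4-methoxyphenyl)ethenyl]-2,3-dihydro-1-benzofuran | COc1ccc(/C=C/c2cc(OC)cc3c2[C@H](c2cc(OC)cc(OC)c2)[C@H](c2ccc(OC)cc2)O3)cc1 | intermediate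
18 | trans-stilbene oxide of 17 (both diastereomers) | COc1ccc(C2OC2c2cc(OC)cc3c2[C@H](c2cc(OC)cc(OC)c2)[C@H](c2ccc(OC)cc2)O3)cc1 | intermediate (not isolated)
19 | tetracyclic alcohol: (2R,3S)-6-methoxy-2-(4-methoxyphenyl)-2,3-dihydrobenzofuran with C3 and C4 bridged by 3,5-dimethoxy-1,2-phenylene (C1 on C3, C2 on Cβ)–Cβ(H)(4-methoxyphenyl)–Cα(H)(OH)–; Cβ S, Cα epimers | OC1c2cc(OC)cc3c2[C@H](c2cc(OC)cc(OC)c2[C@@H]1c1ccc(OC)cc1)[C@H](c1ccc(OC)cc1)O3 | intermediate
20 | 3-iodo-4-methoxybenzaldehyde | COc1ccc(C=O)cc1I | starting material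
21 | 2-(3-iodo-4-methoxyphenyl)-1,3-dioxolane | COc1ccc(C2OCCO2)cc1I | intermediate
22 | methanesulfonate of 19 (Cα epimers) | CS(=O)(=O)OC1c2cc(OC)cc3c2[C@H](c2cc(OC)cc(OC)c2[C@@H]1c1ccc(OC)cc1)[C@H](c1ccc(OC)cc1)O3 | intermediate (not isolated)
23 | [5-(1,3-dioxolan-2-yl)-2-methoxyphenyl]zinc iodide | COc1ccc(C2OCCO2)cc1[Zn]I | intermediate (not isolated)
24 | tetracyclic acetal: as 19 with Cα bearing 5-(1,3-dioxolan-2-yl)-2-methoxyphenyl instead of OH; Cα R, Cβ S, C3 S, C2 R | COc1ccc(C2OCCO2)cc1[C@H]1c2cc(OC)cc3c2[C@H](c2cc(OC)cc(OC)c2[C@@H]1c1ccc(OC)cc1)[C@H](c1ccc(OC)cc1)O3 | intermediate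
25 | tetracyclic aldehyde: as 24 with 5-formyl-2-methoxyphenyl on Cα and 2,3-trans dihydrobenzofuran; Cα R, Cβ S, C3 S, C2 S | COc1ccc(C=O)cc1[C@H]1c2cc(OC)cc3c2[C@H](c2cc(OC)cc(OC)c2[C@@H]1c1ccc(OC)cc1)[C@@H](c1ccc(OC)cc1)O3 | intermediate
26 | methyl 3-hydroxy-5-methoxybenzoate | COC(=O)c1cc(O)cc(OC)c1 | starting material
27 | 2-bromo-1-(3,5-dimethoxyphenyl)ethan-1-one | COc1cc(OC)cc(c1)C(=O)CBr | starting material
28 | methyl 3-[2-(3,5-dimethoxyphenyl)-2-oxoethoxy]-5-methoxybenzoate | COC(=O)c1cc(OC)cc(OCC(=O)c2cc(OC)cc(OC)c2)c1 | intermediate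
29 | methyl 3-(3,5-dimethoxyphenyl)-6-methoxy-1-benzofuran-4-carboxylate | COC(=O)c1cc(OC)cc2occ(-c3cc(OC)cc(OC)c3)c12 | intermediate
30 | 4-bromoanisole | COc1ccc(Br)cc1 | starting material
31 | methyl 3-(3,5-dimethoxyphenyl)-6-methoxy-2-(4-methoxyphenyl)-1-benzofuran-4-carboxylate | COC(=O)c1cc(OC)cc2oc(-c3ccc(OC)cc3)c(-c3cc(OC)cc(OC)c3)c12 | intermediate
32 | [3-(3,5-dimethoxyphenyl)-6-methoxy-2-(4-methoxyphenyl)-1-benzofuran-4-yl]methanol | OCc1cc(OC)cc2oc(-c3ccc(OC)cc3)c(-c3cc(OC)cc(OC)c3)c12 | intermediate
33 | 4-(bromomethyl)-3-(3,5-dimethoxyphenyl)-6-methoxy-2-(4-methoxyphenyl)-1-benzofuran | BrCc1cc(OC)cc2oc(-c3ccc(OC)cc3)c(-c3cc(OC)cc(OC)c3)c12 | intermediate (not isolated)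
34 | diethyl {[3-(3,5-dimethoxyphenyl)-6-methoxy-2-(4-methoxyphenyl)-1-benzofuran-4-yl]methyl}phosphonate | CCOP(=O)(Cc1cc(OC)cc2oc(-c3ccc(OC)cc3)c(-c3cc(OC)cc(OC)c3)c12)OCC | intermediate
35 | decamethyl ether of the target: E-stilbene between C4 of the western benzofuran and ring C of 25 | COc1ccc(-c2oc3cc(OC)cc(/C=C/c4ccc(OC)c([C@H]5c6cc(OC)cc7c6[C@H](c6cc(OC)cc(OC)c6[C@@H]5c5ccc(OC)cc5)[C@@H](c5ccc(OC)cc5)O7)c4)c3c2-c2cc(OC)cc(OC)c2)cc1 | intermediate
36 | CNP0339094.1 (decaphenol; Cα R, Cβ S, C3 S, C2 S; E-stilbene) | Oc1ccc(-c2oc3cc(O)cc(/C=C/c4ccc(O)c([C@H]5c6cc(O)cc7c6[C@H](c6cc(O)cc(O)c6[C@@H]5c5ccc(O)cc5)[C@@H](c5ccc(O)cc5)O7)c4)c3c2-c2cc(O)cc(O)c2)cc1 | target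

**Totals**
Total step count: 19. Longest linear sequence: 13 steps (steps 1–9, 11, 12, 18, 19).

**Steps most likely to fail**

Step 5 (proposed new method). Three processes could defeat it:
- the alkoxide of 11 could undergo a 1,2-hydride shift or prototropic isomerisation to a deoxybenzoin-type ketone before it attacks the ring;
- early loss of the primary silyl ether would let the benzylic alkoxide add to the methide carbon (phthalan formation);
- poor facial selectivity in the final protonation at C3 would matter because the trans isomer belongs to the enantiomeric series once C2 is equilibrated in step 12. It must therefore be separated here; if protonation instead occurred syn to the C2 aryl group, the other enantiomer of the epoxidation ketone would be used in step 4.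

Fallback with known chemistry: set out from benzofuran ester 31 of the western series. Hydrogenation of its C2=C3 bond (H2 under pressure, Pd/C, AcOH/EtOAc) should add syn and give the racemic cis-dihydrobenzofuran ester F1. LiAlH4 reduction gives racemic 14, and preparative HPLC on a chiral stationary phase separates 14 from its enantiomer F2. The route is rejoined at 14.

Step 11. Oxidative addition to the hindered secondary mesylate may be slow, base-induced elimination to the ring-conjugated Cα=Cβ olefin may compete, and aryl transfer to the Cα radical may show poor facial selectivity. Fallback: set out from alcohol 19. Acylation with oxalyl chloride followed by water gives the hydrogen oxalate F3. Its caesium salt (Cs2CO3) is coupled with aryl iodide 21 under [Ir{dF(CF3)ppy}2(dtbbpy)]PF6 (1 mol%), NiBr2·glyme and 4,4′-di-tert-butyl-2,2′-bipyridine with blue light in DMSO/dioxane. The Cα radical then arises by photoredox double decarboxylation instead of from a nickel–mesylate reaction, and the aryl halide is used directly. The route is rejoined at 24.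

Step 9. The stilbene oxide may rearrange by a 1,2-hydride or aryl shift to carbonyl compounds faster than ring B closes the seven-membered ring, and the dioxirane may over-oxidise the electron-rich rings. Fallback: set out from stilbene 17. Syn-dihydroxylation (OsO4 cat., N-methylmorpholine N-oxide, acetone/H2O) gives the isolable diol F4. CF3CO2H in CH2Cl2 at −40 °C should ionise only its 4-methoxybenzylic hydroxyl (Cβ), and the same Friedel–Crafts closure by ring B delivers alcohol 19, where the route is rejoined.

**Further compounds**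
F1 | step 5 | methyl (2R*,3S*)-3-(3,5-dimethoxyphenyl)-6-methoxy-2-(4-methoxyphenyl)-2,3-dihydro-1-benzofuran-4-carboxylate (racemic cis; one enantiomer drawn) | COC(=O)c1cc(OC)cc2c1[C@H](c1cc(OC)cc(OC)c1)[C@H](c1ccc(OC)cc1)O2
F2 | step 5 | [(2S,3R)-3-(3,5-dimethoxyphenyl)-6-methoxy-2-(4-methoxyphenyl)-2,3-dihydro-1-benzofuran-4-yl]methanol (enantiomer of 14, separated off) | OCc1cc(OC)cc2c1[C@@H](c1cc(OC)cc(OC)c1)[C@@H](c1ccc(OC)cc1)O2
F3 | step 11 | hydrogen oxalate of alcohol 19 (Cα epimers) | OC(=O)C(=O)OC1c2cc(OC)cc3c2[C@H](c2cc(OC)cc(OC)c2[C@@H]1c1ccc(OC)cc1)[C@H](c1ccc(OC)cc1)O3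
F4 | step 9 | 1,2-diol from syn-dihydroxylation of the stilbene of 17 (two diastereomers) | COc1ccc(C(O)C(O)c2cc(OC)cc3c2[C@H](c2cc(OC)cc(OC)c2)[C@H](c2ccc(OC)cc2)O3)cc1
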